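**Plan**

- Retrosynthesis: the tertiary C7–O ester is cut first, and its orsellinate ring is unravelled to a triketo chain delivered as an acylketene. The primary acetate is cut back to the allylic alcohol.
- Enabling feature (6H-isochromene numbering: O2, C1, C3, C4, C4a, C5–C8, C8a): ring A, the carbocycle C4a–C5–C6–C7–C8–C8a, carries the C6 ketone directly beside the C7 tertiary carbinol. Both carbons are at carbonyl oxidation level, so this α-ketol is cut at C6–C7 into a C6 aldehyde (acyl-anion donor) and a C7 methyl ketone.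
- The monocyclic pyranylidene acetaldehyde is cut at C4a=C5 (two-carbon formyl olefination of a 4-pyranone). The pyranone is cut at C1–C8a and O2–C1 (formate carbon) and at C4–C4a (enolate acylation).
- Forward order: acyclic enone-diketone, then the pyran ring, then the C5–C6 unit, then ring A by carbene catalysis, then the acetate, and last the arene of the ester, built on the C7 oxygen.
- Stereochemistry: C7 (S), the only stereocentre, is set in the ring-A closure by a chiral triazolylidene. The E side-chain alkene comes from a stabilised-ylide Wittig reaction and is carried through.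

Key step: step 8

Assumption: the aminoindanol-derived triazolium salt is defined as the antipode that gives the (7S)-carbinol, and the ketone is modelled as adding to the enaminol face remote from the indane, with its oxygen over the enol hydroxyl (held on the N-aryl side) and its methyl group under the triazole; the two pyranylidene acetaldehydes are drawn with the formyl group syn to the C8 arm although the push–pull C4a=C5 geometry is expected to equilibrate.

**Route**

Step 1
Reactants: 1 ethyl levulinate (ethyl 4-oxopentanoate)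
Product: 2 ethyl 3-(2-methyl-1,3-dioxolan-2-yl)propanoate
Conditions: ethylene glycol, p-toluenesulfonic acid monohydrate (cat.), PhMe, reflux, Dean–Stark trap
Reagents that add atoms: ethylene glycol, OCCO
Why: Acid-catalysed ketalisation with azeotropic removal of water is routine for levulinates and masks the methyl ketone (the future C7) against the enolate and organolithium steps that follow.

Step 2
Reactants: 2 ethyl 3-(2-methyl-1,3-dioxolan-2-yl)propanoate
Product: 3 N-methoxy-N-methyl-3-(2-methyl-1,3-dioxolan-2-yl)propanamide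
Conditions: MeNH(OMe)·HCl, i-PrMgCl, THF, −20 → 0 °C
Reagents that add atoms: N,O-dimethylhydroxylamine hydrochloride, CNOC.Cl
Why: Direct aminolysis of the ester by the magnesium amide of N,O-dimethylhydroxylamine gives an N-methoxy-N-methylamide that acylates enolates only once through a stable chelate, and the dioxolane is inert to the Grignard base.

Step 3
Reactants: 4 (tert-butyldimethylsilyloxy)acetaldehyde; 5 1-(triphenylphosphoranylidene)propan-2-one
Product: 6 (E)-5-(tert-butyldimethylsilyloxy)pent-3-en-2-one
Conditions: CH2Cl2, 23 °C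
Reagents that add atoms: none
Why: Wittig olefination with a stabilised acyl ylide should give the E-enone selectively and leaves the silyl ether untouched.

Step 4
Reactants: 6 (E)-5-(tert-butyldimethylsilyloxy)pent-3-en-2-one; 3 N-methoxy-N-methyl-3-(2-methyl-1,3-dioxolan-2-yl)propanamide
Product: 7 (E)-1-(tert-butyldimethylsilyloxy)-8-(2-methyl-1,3-dioxolan-2-yl)oct-2-ene-4,6-dione
Conditions: LiN(i-Pr)2, THF, −78 °C; then 3, −78 → 0 °C
Reagents that add atoms: none
Why: Kinetic deprotonation of the enone at its methyl group gives the cross-conjugated lithium dienolate, which is C-acylated by the N-methoxy-N-methylamide (crossed Claisen-type acylation) through a chelated tetrahedral adduct that releases the β-diketone only on work-up.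

Step 5
Reactants: 7 (E)-1-(tert-butyldimethylsilyloxy)-8-(2-methyl-1,3-dioxolan-2-yl)oct-2-ene-4,6-dione; 8 ethyl formate
Product: 10 2-[(E)-3-(tert-butyldimethylsilyloxy)prop-1-enyl]-5-[(2-methyl-1,3-dioxolan-2-yl)methyl]-4H-pyran-4-one, via formyl diketone 9 (not isolated)
Conditions: LiN(i-Pr)2 (2.5 equiv), THF, −78 °C; then 8, −78 → −20 °C; then pyridinium p-toluenesulfonate (cat.), 4 Å MS, PhMe, 50 °C
Reagents that add atoms: none
Why: The β-diketone dianion reacts with ethyl formate at its more basic terminal α′-carbanion (Claisen formylation of a 1,3-diketone dianion), and the resulting 1,3,5-tricarbonyl compound should cyclodehydrate to the 4-pyranone under acid mild enough to spare the ketal and the silyl ether.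

Step 6
Reactants: 10 2-[(E)-3-(tert-butyldimethylsilyloxy)prop-1-enyl]-5-[(2-methyl-1,3-dioxolan-2-yl)methyl]-4H-pyran-4-one; 11 (Z)-1-bromo-2-ethoxyethene
Product: 14 (Z)-2-{2-[(E)-3-(tert-butyldimethylsilyloxy)prop-1-enyl]-5-[(2-methyl-1,3-dioxolan-2-yl)methyl]-4H-pyran-4-ylidene}acetaldehyde, via (Z)-2-ethoxyvinyllithium 12 (not isolated), via tertiary pyranyl carbinol 13 (not isolated)
Conditions: 11, n-BuLi, Et2O, −78 °C; then 10, THF, −78 °C; then 0.5 N aq. HCl, THF, 0 °C
Reagents that add atoms: water, O
Why: Hard 1,2-addition of the vinyllithium to the pyranone carbonyl (as in organometallic routes to 4-substituted pyrylium salts) is followed by acid-triggered ionisation to a pyrylium/oxocarbenium ion that water captures at the ethoxy-bearing carbon, the formyl-olefination sequence known for 2-ethoxyvinyllithium, so the C5–C6 unit arrives directly at the aldehyde oxidation level.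

Step 7
Reactants: 14 (Z)-2-{2-[(E)-3-(tert-butyldimethylsilyloxy)prop-1-enyl]-5-[(2-methyl-1,3-dioxolan-2-yl)methyl]-4H-pyran-4-ylidene}acetaldehyde
Product: 15 (Z)-2-{2-[(E)-3-(tert-butyldimethylsilyloxy)prop-1-enyl]-5-(2-oxopropyl)-4H-pyran-4-ylidene}acetaldehyde
Conditions: Ce(OTf)3 (cat.), MeNO2 saturated with H2O, 23 °C
Reagents that add atoms: water, O
Why: Lewis-acid-catalysed ketal hydrolysis under nearly neutral conditions should free the methyl ketone while the primary silyl ether and the push–pull dienal persist.

Step 8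
Reactants: 15 (Z)-2-{2-[(E)-3-(tert-butyldimethylsilyloxy)prop-1-enyl]-5-(2-oxopropyl)-4H-pyran-4-ylidene}acetaldehyde
Product: 16 (S)-3-[(E)-3-(tert-butyldimethylsilyloxy)prop-1-enyl]-7-hydroxy-7-methyl-7,8-dihydro-6H-isochromen-6-one
Conditions: cis-2-(pentafluorophenyl)-5a,10b-dihydro-4H,6H-indeno[2,1-b][1,2,4]triazolo[4,3-d][1,4]oxazin-2-ium tetrafluoroborate (15 mol %, enantiomer giving (S)-16), KOAc (30 mol %), 4 Å MS, THF, 23 °C
Reagents that add atoms: none
Why: Proposed new method: the triazolylidene released by KOAc adds to the C6 aldehyde, proton transfer gives a vinylogous enaminol (acyl-anion equivalent) whose C6 carbon attacks the tethered C7 methyl ketone, and collapse of the adduct expels the carbene and leaves the conjugated ketol. The closest known reaction type is the enantioselective intramolecular aldehyde–ketone crossed benzoin that gives six-membered tertiary α-ketols with the same aminoindanol triazolium salts; what is untested is a doubly vinylogous formate as the acyl-anion donor. Ring A closes in a 6-exo-trig mode on the ketone carbonyl. The C7 configuration is set by the catalyst: the indane shields one face of the enaminol, the ketone oxygen is held over the enol hydroxyl by hydrogen bonding and the methyl group lies under the triazole, which selects one enantioface of the ketone. The step needs acyl-anion rather than homoenolate reactivity and benzoin rather than aldol closure from C8: the substrate secures the first because the homoenolate terminus C4a is fully substituted, lies inside the pyran and could only close a four-membered ring onto C7, while the second relies on the weak acetate base, which should leave the C8 methylene un-enolised. The push–pull C4a=C5 bond rotates readily, so material with the formyl group anti to the arm can still reach C7, and the product, a conjugated pyranylidene ketone, is too poor an electrophile for retro-benzoin.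

Step 9
Reactants: 16 (S)-3-[(E)-3-(tert-butyldimethylsilyloxy)prop-1-enyl]-7-hydroxy-7-methyl-7,8-dihydro-6H-isochromen-6-one
Product: 17 (S)-7-hydroxy-3-[(E)-3-hydroxyprop-1-enyl]-7-methyl-7,8-dihydro-6H-isochromen-6-one
Conditions: HF·pyridine, pyridine, THF, 0 → 23 °C
Reagents that add atoms: none
Why: Buffered fluoride desilylation cleaves the primary silyl ether without the strong base that could provoke α-ketol rearrangement, and the quaternary C7 centre cannot epimerise.

Step 10
Reactants: 17 (S)-7-hydroxy-3-[(E)-3-hydroxyprop-1-enyl]-7-methyl-7,8-dihydro-6H-isochromen-6-one; 18 acetic anhydride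
Product: 19 (E)-3-[(S)-7-hydroxy-7-methyl-6-oxo-7,8-dihydro-6H-isochromen-3-yl]prop-2-enyl acetate
Conditions: 18, pyridine, CH2Cl2, 0 °C
Reagents that add atoms: none
Why: Pyridine-mediated acetylation without an acyl-transfer catalyst is selective for the primary allylic alcohol over the hindered tertiary α-ketol hydroxyl.

Step 11
Reactants: 20 2,2,6-trimethyl-4H-1,3-dioxin-4-one; 21 acetyl chloride
Product: 22 2,2-dimethyl-6-(2-oxopropyl)-4H-1,3-dioxin-4-one
Conditions: LiN(SiMe3)2, THF, −78 °C; then 21, −78 °C
Reagents that add atoms: none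
Why: The lithium dienolate of the dioxinone is C-acylated at its γ-carbon by the acid chloride (vinylogous Claisen acylation), the standard entry to keto-dioxinones.

Step 12
Reactants: 22 2,2-dimethyl-6-(2-oxopropyl)-4H-1,3-dioxin-4-one; 23 N-methoxy-N-methylacetamide
Product: 24 6-(2,4-dioxopentyl)-2,2-dimethyl-4H-1,3-dioxin-4-one
Conditions: LiN(i-Pr)2 (2.1 equiv), THF, −78 °C; then 23, −78 → −40 °C
Reagents that add atoms: none
Why: The dianion of the keto-dioxinone reacts at its terminal methyl carbanion with the N-methoxy-N-methylamide (Claisen-type acylation) to give the diketo-dioxinone that serves as a masked triketo-acylketene.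

Step 13
Reactants: 19 (E)-3-[(S)-7-hydroxy-7-methyl-6-oxo-7,8-dihydro-6H-isochromen-3-yl]prop-2-enyl acetate; 24 6-(2,4-dioxopentyl)-2,2-dimethyl-4H-1,3-dioxin-4-one
Product: 27 (S)-3-[(E)-3-acetoxyprop-1-enyl]-7-methyl-6-oxo-7,8-dihydro-6H-isochromen-7-yl 2,4-dihydroxy-6-methylbenzoate (CNP0115558.1), via acylketene 25 (not isolated), via triketo ester 26 (not isolated)
Conditions: 24 (excess), PhMe, 110 °C; then Et3N, CH2Cl2, 23 °C; then AcOH
Reagents that add atoms: none
Why: Thermal retro-Diels–Alder loss of acetone from the dioxinone gives an acylketene that a hindered tertiary alcohol can capture without activation, and amine-mediated 2,7-aldol cyclisation and dehydration of the triketo ester (biomimetic resorcylate aromatisation) builds the orsellinate under conditions that spare the allylic acetate and cannot touch the non-enolisable C7 centre.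

**Compound list**

1 | ethyl levulinate | CCOC(=O)CCC(C)=O | starting material
2 | ethyl 3-(2-methyl-1,3-dioxolan-2-yl)propanoate | CCOC(=O)CCC1(C)OCCO1 | intermediate
3 | N-methoxy-N-methyl-3-(2-methyl-1,3-dioxolan-2-yl)propanamide | CON(C)C(=O)CCC1(C)OCCO1 | intermediate
4 | (tert-butyldimethylsilyloxy)acetaldehyde | CC(C)(C)[Si](C)(C)OCC=O | starting material
5 | 1-(triphenylphosphoranylidene)propan-2-one | CC(=O)C=P(c1ccccc1)(c1ccccc1)c1ccccc1 | starting material
6 | (E)-5-(tert-butyldimethylsilyloxy)pent-3-en-2-one | CC(=O)/C=C/CO[Si](C)(C)C(C)(C)C | intermediate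
7 | (E)-1-(tert-butyldimethylsilyloxy)-8-(2-methyl-1,3-dioxolan-2-yl)oct-2-ene-4,6-dione | CC(C)(C)[Si](C)(C)OC/C=C/C(=O)CC(=O)CCC1(C)OCCO1 | intermediate
8 | ethyl formate | CCOC=O | starting material
9 | (E)-8-(tert-butyldimethylsilyloxy)-2-[(2-methyl-1,3-dioxolan-2-yl)methyl]-3,5-dioxooct-6-enal (formyl diketone, not isolated) | CC(C)(C)[Si](C)(C)OC/C=C/C(=O)CC(=O)C(C=O)CC1(C)OCCO1 | intermediate
10 | 2-[(E)-3-(tert-butyldimethylsilyloxy)prop-1-enyl]-5-[(2-methyl-1,3-dioxolan-2-yl)methyl]-4H-pyran-4-one | CC(C)(C)[Si](C)(C)OC/C=C/C1=CC(=O)C(CC2(C)OCCO2)=CO1 | intermediate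
11 | (Z)-1-bromo-2-ethoxyethene | CCO/C=C\Br | starting material
12 | (Z)-2-ethoxyvinyllithium (not isolated) | [Li]/C=C\OCC | intermediate
13 | 2-[(E)-3-(tert-butyldimethylsilyloxy)prop-1-enyl]-4-[(Z)-2-ethoxyvinyl]-5-[(2-methyl-1,3-dioxolan-2-yl)methyl]-4H-pyran-4-ol (racemic, formed as its lithium alkoxide, not isolated) | CCO/C=C\C1(O)C=C(/C=C/CO[Si](C)(C)C(C)(C)C)OC=C1CC2(C)OCCO2 | intermediate
14 | (Z)-2-{2-[(E)-3-(tert-butyldimethylsilyloxy)prop-1-enyl]-5-[(2-methyl-1,3-dioxolan-2-yl)methyl]-4H-pyran-4-ylidene}acetaldehyde | CC(C)(C)[Si](C)(C)OC/C=C/C1=C/C(=C/C=O)C(CC2(C)OCCO2)=CO1 | intermediate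
15 | (Z)-2-{2-[(E)-3-(tert-butyldimethylsilyloxy)prop-1-enyl]-5-(2-oxopropyl)-4H-pyran-4-ylidene}acetaldehyde | CC(C)(C)[Si](C)(C)OC/C=C/C1=C/C(=C/C=O)C(CC(C)=O)=CO1 | intermediate
16 | (S)-3-[(E)-3-(tert-butyldimethylsilyloxy)prop-1-enyl]-7-hydroxy-7-methyl-7,8-dihydro-6H-isochromen-6-one | CC(C)(C)[Si](C)(C)OC/C=C/C1=CC2=CC(=O)[C@@](C)(O)CC2=CO1 | intermediate
17 | (S)-7-hydroxy-3-[(E)-3-hydroxyprop-1-enyl]-7-methyl-7,8-dihydro-6H-isochromen-6-one | OC/C=C/C1=CC2=CC(=O)[C@@](C)(O)CC2=CO1 | intermediate
18 | acetic anhydride | CC(=O)OC(C)=O | starting material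
19 | (E)-3-[(S)-7-hydroxy-7-methyl-6-oxo-7,8-dihydro-6H-isochromen-3-yl]prop-2-enyl acetate | CC(=O)OC/C=C/C1=CC2=CC(=O)[C@@](C)(O)CC2=CO1 | intermediate
20 | 2,2,6-trimethyl-4H-1,3-dioxin-4-one | CC1=CC(=O)OC(C)(C)O1 | starting material
21 | acetyl chloride | CC(Cl)=O | starting material
22 | 2,2-dimethyl-6-(2-oxopropyl)-4H-1,3-dioxin-4-one | CC(=O)CC1=CC(=O)OC(C)(C)O1 | intermediate
23 | N-methoxy-N-methylacetamide | CON(C)C(C)=O | starting material
24 | 6-(2,4-dioxopentyl)-2,2-dimethyl-4H-1,3-dioxin-4-one | CC(=O)CC(=O)CC1=CC(=O)OC(C)(C)O1 | intermediate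
25 | 3,5,7-trioxooct-1-en-1-one (acylketene, not isolated) | CC(=O)CC(=O)CC(=O)C=C=O | intermediate
26 | (S)-3-[(E)-3-acetoxyprop-1-enyl]-7-methyl-6-oxo-7,8-dihydro-6H-isochromen-7-yl 3,5,7-trioxooctanoate (not isolated) | CC(=O)OC/C=C/C1=CC2=CC(=O)[C@@](C)(OC(=O)CC(=O)CC(=O)CC(C)=O)CC2=CO1 | intermediate
27 | (S)-3-[(E)-3-acetoxyprop-1-enyl]-7-methyl-6-oxo-7,8-dihydro-6H-isochromen-7-yl 2,4-dihydroxy-6-methylbenzoate (CNP0115558.1) | CC(=O)OC/C=C/C1=CC2=CC(=O)[C@@](C)(OC(=O)c3c(C)cc(O)cc3O)CC2=CO1 | target

**Step count and risks**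

Total step count: 13. Longest linear sequence: 10 steps (steps 1, 2, 4, 5, 6, 7, 8, 9, 10, 13).

The three steps most likely to fail:

Step 8 (Proposed new method). The conjugated enaminol may be protonated at C4a and drained into an acyl azolium (internal redox) instead of attacking C7. The base may also trigger aldol closure from C8 onto the aldehyde, or enantiofacial discrimination at the ketone may be poor. The fallback uses known chemistry, sets out from 15 and returns at 16. Reductive ketyl–carbonyl (pinacol) cyclisation of 15 with SmI2 in THF/t-BuOH at −78 °C should form the same C6–C7 bond and give the racemic cis-diol rac-(6R,7S)-3-[(E)-3-(tert-butyldimethylsilyloxy)prop-1-enyl]-7-methyl-7,8-dihydro-6H-isochromene-6,7-diol F1. Oxidation of its secondary allylic carbinol with Dess–Martin periodinane (the tertiary hydroxyl is inert) gives the racemic ketol rac-3-[(E)-3-(tert-butyldimethylsilyloxy)prop-1-enyl]-7-hydroxy-7-methyl-7,8-dihydro-6H-isochromen-6-one F2. Its enantiomers are separated by preparative chromatography on a cellulose tris(3,5-dimethylphenylcarbamate) stationary phase, and the (S)-enantiomer is 16.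

Step 13. Capture of the acylketene by the hindered, electron-poor tertiary hydroxyl may be slower than self-cyclisation or dimerisation of the ketene. The methylene of the new β-keto ester may also condense with the neighbouring C6 ketone before the chain aromatises. The fallback sets out from 19 and returns at 27 with a pre-formed arene. Commercial orsellinic acid is persilylated (t-BuMe2SiCl, imidazole, DMF) to tert-butyldimethylsilyl 2,4-bis(tert-butyldimethylsilyloxy)-6-methylbenzoate F3. Oxalyl chloride with catalytic DMF converts the silyl ester into 2,4-bis(tert-butyldimethylsilyloxy)-6-methylbenzoyl chloride F4. Acylation of 19 with F4 (Et3N, 4-dimethylaminopyridine, CH2Cl2, 40 °C) gives (S)-3-[(E)-3-acetoxyprop-1-enyl]-7-methyl-6-oxo-7,8-dihydro-6H-isochromen-7-yl 2,4-bis(tert-butyldimethylsilyloxy)-6-methylbenzoate F5. Et3N·3HF in THF then removes the two aryl silyl ethers without touching the allylic acetate and gives 27.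

Step 6. The vinyllithium may add in a conjugate sense at C1 or through the side-chain diene, or deprotonate the allylic silyloxymethylene group. On acidification the intermediate cation may be captured by water at a ring carbon, leading to ring opening instead of transposition. The fallback sets out from 10 and returns at 14 through a propargylic rearrangement. Addition of HC≡CMgBr in THF at 0 °C gives 2-[(E)-3-(tert-butyldimethylsilyloxy)prop-1-enyl]-4-ethynyl-5-[(2-methyl-1,3-dioxolan-2-yl)methyl]-4H-pyran-4-ol F6. Meyer–Schuster rearrangement of this carbinol, which has no β-hydrogen for the competing enyne pathway, with catalytic Ph3PAuNTf2 in wet THF at 23 °C should deliver 14.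

**Further compounds**

F1 | step 8 | rac-(6R,7S)-3-[(E)-3-(tert-butyldimethylsilyloxy)prop-1-enyl]-7-methyl-7,8-dihydro-6H-isochromene-6,7-diol (cis, both enantiomers) | CC(C)(C)[Si](C)(C)OC/C=C/C1=CC2=C[C@@H](O)[C@@](C)(O)CC2=CO1.CC(C)(C)[Si](C)(C)OC/C=C/C1=CC2=C[C@H](O)[C@](C)(O)CC2=CO1
F2 | step 8 | rac-3-[(E)-3-(tert-butyldimethylsilyloxy)prop-1-enyl]-7-hydroxy-7-methyl-7,8-dihydro-6H-isochromen-6-one (both enantiomers) | CC(C)(C)[Si](C)(C)OC/C=C/C1=CC2=CC(=O)[C@@](C)(O)CC2=CO1.CC(C)(C)[Si](C)(C)OC/C=C/C1=CC2=CC(=O)[C@](C)(O)CC2=CO1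
F3 | step 13 | tert-butyldimethylsilyl 2,4-bis(tert-butyldimethylsilyloxy)-6-methylbenzoate | Cc1cc(O[Si](C)(C)C(C)(C)C)cc(O[Si](C)(C)C(C)(C)C)c1C(=O)O[Si](C)(C)C(C)(C)C
F4 | step 13 | 2,4-bis(tert-butyldimethylsilyloxy)-6-methylbenzoyl chloride | Cc1cc(O[Si](C)(C)C(C)(C)C)cc(O[Si](C)(C)C(C)(C)C)c1C(Cl)=O
F5 | step 13 | (S)-3-[(E)-3-acetoxyprop-1-enyl]-7-methyl-6-oxo-7,8-dihydro-6H-isochromen-7-yl 2,4-bis(tert-butyldimethylsilyloxy)-6-methylbenzoate | CC(=O)OC/C=C/C1=CC2=CC(=O)[C@@](C)(OC(=O)c3c(C)cc(O[Si](C)(C)C(C)(C)C)cc3O[Si](C)(C)C(C)(C)C)CC2=CO1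
F6 | step 6 | 2-[(E)-3-(tert-butyldimethylsilyloxy)prop-1-enyl]-4-ethynyl-5-[(2-methyl-1,3-dioxolan-2-yl)methyl]-4H-pyran-4-ol (racemic) | C#CC1(O)C=C(/C=C/CO[Si](C)(C)C(C)(C)C)OC=C1CC2(C)OCCO2
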